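## Structural features

The target is a biflavonoid in which two C15 units share one diaryl ether oxygen: C6 of ring A of a (2S)-flavanone (5-OH, 7-OMe, 4'-OH) is bonded through oxygen to C4' of ring B of a 5,7-dihydroxyflavone. Ring A of the flavanone is substituted at five of its six carbons (C4a, C5, C6, C7, C8a), so the ether oxygen at C6 lies between the C5 hydroxyl and the C7 methoxy group. The three oxygens at C5, C7 and C8a each end in a different state: free phenol, methyl ether and ring ether. The only stereocenter is C2 of the flavanone and it has no stereogenic neighbour. It is a benzylic ether carbon β to the C4 ketone, so it can open to the 2'-hydroxychalcone by retro-oxa-Michael reaction under base, and more easily once the 4'-hydroxyl is free. Other fragile features are the four phenols (two chelated to the C4 carbonyls), the phloroglucinol-type ring A of the flavone (nucleophilic at C6 and C8) and, in protected intermediates, a 5,7-dialkoxyflavan-4-ol that ionises readily in acid. The real difficulty is the order of events: the second heterocycle has to be built on a molecule that already holds C2, without epimerising it, and the hindered ether has to be made early. The key step uses the fact that flavone ring C (O1, C2, C3, C4, C4a, C8a) is an ortho-hydroxyaryl ynone in masked form. C4 lies between the aryl carbon C4a and C3, so it can arrive as carbon monoxide between an aryl iodide and a terminal alkyne, after which the oxygen on C8a closes onto C2.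

## Logic of the disconnections

**23 to 22.** The three O–CH2Ph bonds and the O–CH3 bond at C5 of the flavanone are cut last. All four are cleavable by one boron Lewis acid, the methyl ether because it is chelated to the C4 ketone. This leaves 22 with no free phenol. The forward step must spare the C7 methyl ether and the C2 configuration.

**22 to 21 to 20.** No skeletal bond is cut; the C4 ketone is traced back to a carbinol and then to its silyl ether. The reason is that the flavone must be built while no enolisable ketone stands β to C2. The forward steps (fluoride, then a buffered neutral oxidant) must avoid acid, since the free carbinol ionises easily.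

**20 to 17, 15 and carbon monoxide.** The bonds C4a–C4, C3–C4 and O1–C2 of the flavone are cut. This is the most convergent cut: it separates a one-step ring A fragment from the whole flavanone half, and C4 becomes a gas. The forward step must insert carbon monoxide before alkynyl transfer and must close 6-endo.

**17 to 16.** The C–I bond is cut. The forward iodination must go ortho to the free hydroxyl and not between the two benzyloxy groups.

**15 to 13 to 12.** The terminal alkyne carbon is removed and the remaining carbon is traced through an aldehyde and a benzylic alcohol to a methyl ester. The ester is inert in all earlier steps and activates the aryl fluoride used at the start. The forward steps need a silyl ether that survives hydride reduction and K2CO3 in methanol.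

**12 to 11 to 10.** The Si–O bond and the C4–H bond are cut, which leads back to the flavanone. The forward reduction must be fast and cold so that C2 does not open. Its cis selectivity is welcome but not essential, because C4 is oxidised again later.

**10 to 8 and 9.** The C2–aryl bond is cut. This makes the stereocenter by catalyst control on a flat chromone. The forward conjugate arylation must be enantioselective and non-basic.

**8 to 6.** O1–C2 and C2–C3 are cut, so that C2 becomes a one-carbon amide acetal unit added to a methyl ketone.

**6 to 5.** The aryl–acyl bond is cut. Ring A of 5 is symmetric and its only two free positions are equivalent, so no regiochemical demand arises.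

**5 to 3.** The aryl C–O bond is traced to an aryl C–CHO bond. The aldehyde activates nothing harmful and is exchanged for oxygen by peracid. The forward step requires aryl migration and not hydride migration.

**3 to 1 and 2.** The diaryl ether C–O bond on the benzoate ring is cut. This forms the hindered ether first, on the simplest possible partners. The forward step needs a 2,6-disubstituted phenoxide to displace fluoride.

## Other disconnections considered

**Alternative 1:** The cut runs through ring A of the flavanone at C4a–C5, C8–C8a and C5–C6. It leaves the cyclobutenone A2 (C5 to C8, with the ether oxygen and the methoxy group already attached) and the siloxyalkyne A3 (C4a, C8a and the side chain with the carbinol stereocenter).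

- **Forward step.** A2 and A3 are heated in toluene. Four-electron ring opening of A2, [2+2] addition to A3, a second ring opening and six-electron closure (a Danheiser-type benzannulation) should give phenol A1.
- **Structural correction.** With only two carbons between ring A and the benzylic carbinol, the later ring closure would give a five-membered and not a six-membered oxygen ring. A1 and A3 are therefore drawn with C4 in place as a second silylated carbinol.
- **In favour.** All five substituents of ring A are placed by the regiochemistry of the annulation. The hindered C6–O bond exists before the ring does, so no substitution at a doubly flanked phenol is needed. The ring A oxygens are differentiated from the start (free C5–OH, silylated C8a–O, methylated C7–O), so no late selective demethylation is required. On these two points the alternative is better than the chosen plan.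
- **Against.** A2 has no short, reliable preparation and carries an acidic hydrogen on its sp3 carbon. A3 is a hydrolytically labile siloxyalkyne that needs its own stereocontrolled synthesis. After the annulation, ring C must still be closed by a Mitsunobu-type etherification with inversion at a benzylic carbinol, which can ionise and erode the configuration. Two carbinols and two phenols must be told apart for this, and C4 must then be oxidised.
- **Comparison.** The chosen plan sets C2 by catalyst control and makes no further bond at that carbon. The alternative makes the C2–O bond by substitution. Its step count, with the syntheses of A2 and A3 included, should exceed that of the chosen plan.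

**Alternative 2:** The cut is C4a–C5 of the flavone, which traces ring A to the β-keto ester arm of pyranone A5.

- **Forward step.** Mg(OMe)2 in methanol should effect a Claisen-type C-acylation of the ester carbonyl by pyranone C3 and, after enolisation, give the 5,7-dihydroxyflavone A4.
- **In favour.** The step is biomimetic and needs no transition metal, no pressure of carbon monoxide and no regioselective iodination. The flavone 5,7-diol arrives unprotected, so two benzyl ethers fewer are carried; on protecting-group count for the flavone half it is better than the chosen plan. No stereocenter is present when the base is used, so it is the equal of the chosen plan on configurational safety at that stage.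
- **Against.** A5 needs a polycarbonyl chain assembled by several carbanion acylations, and an aldol-type closure competes with the Claisen mode. More serious, the flavone is made first. The whole flavanone half (phenol release, ring acylation, chromone formation, asymmetric arylation, C5 demethylation) must then be built next to a free phloroglucinol-type ring. In the counterpart of step 3 the acylation would have to choose between two electron-rich rings. Protecting the diol to avoid this removes the advantage.
- **Comparison.** The chosen plan keeps every electrophilic step on a molecule with one reactive ring and joins the halves late. The alternative is more linear and should be longer.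

**Alternative 3:** The cut is C4–C4a of the flavanone, which traces ring C to the (S)-3-aryl-3-aryloxypropanoic acid A7.

- **Forward step.** Activation with (CF3CO)2O should bring about an intramolecular Friedel–Crafts acylation at the carbon ortho to the ether oxygen and give A6.
- **In favour.** The acylated ring is symmetric, so no regiochemical question arises; here the alternative is the equal of the chosen plan, in which step 3 acylates a symmetric ring as well. The C4 ketone is formed directly, with no reduction, silylation, desilylation and reoxidation. On endgame step economy the alternative is better than the chosen plan. The flavone in A7 can be made earlier on an achiral substrate, even by the same carbonylative annulation.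
- **Against.** In A7 the C2–O bond is a benzylic aryl ether β to an activated carboxyl. Under strongly acidic acylating conditions, β-elimination of the aryloxide and ionisation at C2 threaten both yield and optical purity; this is why the 4'-oxygen is acetylated. The benzyloxy-substituted ring A of the flavone can be trifluoroacetylated. A7 itself requires a C2–O bond made by substitution at a benzylic carbinol. The same selective C5 demethylation is still needed at the end.
- **Comparison.** The alternative is shorter but exposes the stereocenter twice to conditions that can ionise it. The chosen plan is longer and keeps C2 away from every bond-forming event after step 5.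

Key step: step 11

Assumption 1: 3,5-bis(benzyloxy)phenol is taken to be a catalogue compound, which removes the statistical benzylation of phloroglucinol from the route.

Assumption 2: the facial sense of the pyridine–oxazoline palladium catalyst on the chromone is taken to follow that of cyclic enones, so that the (R)-ligand leads to the 2S product; if the sense were the reverse, the (S)-ligand would be used with nothing else changed.

## Route

Step 1
Reactants: 1 syringaldehyde; 2 methyl 4-fluorobenzoate
Product: 3 methyl 4-(4-formyl-2,6-dimethoxyphenoxy)benzoate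
Conditions: Cs2CO3, DMSO, 110 °C
Reagents that add atoms: none
Why: Nucleophilic aromatic substitution (SNAr): the phenoxide adds para to the ester, the Meisenheimer adduct is stabilised by the ester, and fluoride leaves; the cesium phenoxide in DMSO should be reactive enough despite its two ortho methoxy groups.

Step 2
Reactants: 3 methyl 4-(4-formyl-2,6-dimethoxyphenoxy)benzoate
Product: 5 methyl 4-(4-hydroxy-2,6-dimethoxyphenoxy)benzoate, via aryl formate 4 (not isolated)
Conditions: mCPBA, CH2Cl2, 0 °C to rt; then K2CO3 (cat.), MeOH, rt
Reagents that add atoms: 3-chloroperoxybenzoic acid (mCPBA), O=C(OO)c1cccc(Cl)c1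
Why: Baeyer–Villiger (Dakin-type) oxidation: the oxygenated aryl group migrates in the Criegee adduct in preference to hydride, as with 3,4,5-trialkoxybenzaldehydes, and the formate is methanolysed; the benzoate ring is inert to peracid.

Step 3
Reactants: 5 methyl 4-(4-hydroxy-2,6-dimethoxyphenoxy)benzoate
Product: 6 methyl 4-(3-acetyl-4-hydroxy-2,6-dimethoxyphenoxy)benzoate
Conditions: Ac2O, BF3·OEt2, 80 °C; then H2O/MeOH, 60 °C
Reagents that add atoms: acetic anhydride, CC(=O)OC(C)=O
Why: Friedel–Crafts C-acylation (through the aryl acetate and a Fries-type shift): the only free positions of the phenol ring are the two equivalent carbons ortho to the hydroxyl, the ketone is held as a difluoroboron chelate that prevents a second acylation, and the benzoate ring is deactivated.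

Step 4
Reactants: 6 methyl 4-(3-acetyl-4-hydroxy-2,6-dimethoxyphenoxy)benzoate
Product: 8 methyl 4-[(5,7-dimethoxy-4-oxo-4H-chromen-6-yl)oxy]benzoate, via enaminone 7 (not isolated)
Conditions: Me2NCH(OMe)2, toluene, 100 °C; then conc. HCl, CH2Cl2, rt
Reagents that add atoms: N,N-dimethylformamide dimethyl acetal, COC(OC)N(C)C
Why: Enaminone route to chromones: the methyl ketone condenses with the amide acetal, and acid then promotes conjugate addition of the phenol and loss of dimethylamine (6-endo addition–elimination), which closes the pyranone.

Step 5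
Reactants: 8 methyl 4-[(5,7-dimethoxy-4-oxo-4H-chromen-6-yl)oxy]benzoate; 9 4-(benzyloxy)phenylboronic acid
Product: 10 methyl 4-({(2S)-2-[4-(benzyloxy)phenyl]-5,7-dimethoxy-4-oxo-3,4-dihydro-2H-chromen-6-yl}oxy)benzoate
Conditions: Pd(OCOCF3)2 (5 mol %), (R)-4-tert-butyl-2-(pyridin-2-yl)-4,5-dihydrooxazole (6 mol %), NH4PF6 (30 mol %), H2O (5 equiv), ClCH2CH2Cl, 60 °C
Reagents that add atoms: none
Why: Enantioselective conjugate arylation of a chromone (Hayashi–Miyaura type, with a cationic complex of divalent palladium): the aryl group passes from boron to palladium, adds across C2=C3, and the palladium enolate is protonated by water. The tert-butyl group of the ligand shields one face of the enone in the carbopalladation and so sets C2 as S. The medium is not basic, so the flavanone cannot racemise by ring opening.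

Step 6
Reactants: 10 methyl 4-({(2S)-2-[4-(benzyloxy)phenyl]-5,7-dimethoxy-4-oxo-3,4-dihydro-2H-chromen-6-yl}oxy)benzoate
Product: 11 methyl 4-({(2S,4S)-2-[4-(benzyloxy)phenyl]-4-hydroxy-5,7-dimethoxy-3,4-dihydro-2H-chromen-6-yl}oxy)benzoate
Conditions: NaBH4, MeOH/THF, −10 to 0 °C
Reagents that add atoms: none
Why: Borohydride reduction of the aryl ketone: with the C2 aryl group equatorial on the half-chair, axial hydride attack should give the equatorial 2,4-cis carbinol (4S, substrate control; this center is removed again in step 13). The benzoate ester is not reduced at this temperature, and the cold, fast reduction leaves no time for retro-oxa-Michael opening.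

Step 7
Reactants: 11 methyl 4-({(2S,4S)-2-[4-(benzyloxy)phenyl]-4-hydroxy-5,7-dimethoxy-3,4-dihydro-2H-chromen-6-yl}oxy)benzoate
Product: 12 methyl 4-({(2S,4S)-2-[4-(benzyloxy)phenyl]-4-[(tert-butyldimethylsilyl)oxy]-5,7-dimethoxy-3,4-dihydro-2H-chromen-6-yl}oxy)benzoate
Conditions: TBSCl, imidazole, DMAP (cat.), DMF, rt
Reagents that add atoms: tert-butyldimethylsilyl chloride, CC(C)(C)[Si](C)(C)Cl
Why: Silylation of a secondary alcohol under basic conditions, which avoid ionisation of the electron-rich benzylic carbinol; the silyl ether shields C4 from the oxidant of step 9.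

Step 8
Reactants: 12 methyl 4-({(2S,4S)-2-[4-(benzyloxy)phenyl]-4-[(tert-butyldimethylsilyl)oxy]-5,7-dimethoxy-3,4-dihydro-2H-chromen-6-yl}oxy)benzoate
Product: 13 [4-({(2S,4S)-2-[4-(benzyloxy)phenyl]-4-[(tert-butyldimethylsilyl)oxy]-5,7-dimethoxy-3,4-dihydro-2H-chromen-6-yl}oxy)phenyl]methanol
Conditions: i-Bu2AlH, CH2Cl2, −78 to 0 °C; aq. potassium sodium tartrate
Reagents that add atoms: none
Why: Reduction of the ester to the primary alcohol with an aluminium hydride; silyl, benzyl and methyl ethers are inert, and full reduction is more dependable for an aryl ester than a stop at the aldehyde.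

Step 9
Reactants: 13 [4-({(2S,4S)-2-[4-(benzyloxy)phenyl]-4-[(tert-butyldimethylsilyl)oxy]-5,7-dimethoxy-3,4-dihydro-2H-chromen-6-yl}oxy)phenyl]methanol
Product: 15 {[(2S,4S)-2-[4-(benzyloxy)phenyl]-6-(4-ethynylphenoxy)-5,7-dimethoxy-3,4-dihydro-2H-chromen-4-yl]oxy}(tert-butyl)dimethylsilane, via aldehyde 14 (not isolated)
Conditions: MnO2, THF, rt; then MeOH, K2CO3, dimethyl (1-diazo-2-oxopropyl)phosphonate, rt
Reagents that add atoms: dimethyl (1-diazo-2-oxopropyl)phosphonate (Ohira–Bestmann reagent), COP(=O)(OC)C(=[N+]=[N-])C(C)=O
Why: Benzylic oxidation with MnO2 followed in the same flask by Seyferth–Gilbert homologation in the Ohira–Bestmann variant: methoxide removes the acetyl group, the diazophosphonate anion adds to the aldehyde, and loss of phosphate and dinitrogen with a 1,2-shift gives the terminal alkyne. The conditions are mildly basic, so the silyl ether and C2 are untouched.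

Step 10
Reactants: 16 3,5-bis(benzyloxy)phenol
Product: 17 3,5-bis(benzyloxy)-2-iodophenol
Conditions: N-iodosuccinimide, CH2Cl2, −20 to 0 °C, dark
Reagents that add atoms: N-iodosuccinimide, O=C1CCC(=O)N1I
Why: Electrophilic aromatic iodination: the two equivalent carbons ortho to the hydroxyl are each flanked by one benzyloxy group and the small hydroxyl, whereas the para carbon lies between two benzyloxy groups, so statistics and sterics should both favour C2; one equivalent at low temperature limits di-iodination.

Step 11
Reactants: 17 3,5-bis(benzyloxy)-2-iodophenol; 15 {[(2S,4S)-2-[4-(benzyloxy)phenyl]-6-(4-ethynylphenoxy)-5,7-dimethoxy-3,4-dihydro-2H-chromen-4-yl]oxy}(tert-butyl)dimethylsilane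
Product: 20 5,7-bis(benzyloxy)-2-[4-({(2S,4S)-2-[4-(benzyloxy)phenyl]-4-[(tert-butyldimethylsilyl)oxy]-5,7-dimethoxy-3,4-dihydro-2H-chromen-6-yl}oxy)phenyl]-4H-chromen-4-one, via ynone 18 (not isolated), via enaminone 19 (not isolated)
Conditions: PdCl2(PPh3)2 (5 mol %), CO (20 atm), Et2NH, 120 °C
Reagents that add atoms: carbon monoxide, [C-]#[O+]
Why: Zerovalent palladium, formed in the flask from PdCl2(PPh3)2, inserts into the C–I bond of 17; carbon monoxide then inserts to give an aroyl complex of divalent palladium, the amine-activated alkyne 15 transfers its alkynyl group, and reductive elimination releases ynone 18 (bonds C4a–C4 and C3–C4). Et2NH adds to 18 in conjugate fashion to give enaminone 19, and the ortho phenol then attacks the β-carbon and expels the amine, so ring C of the flavone closes by a 6-endo addition–elimination that forms O1–C2. The closest known reaction type is the palladium-catalysed carbonylative annulation of ortho-iodophenols with terminal alkynes to flavones. No stereocenter is created; C2 and C4 of the flavan are spectators, and because C4 is a silylated carbinol there is no enolisable ketone through which C2 could open in the hot amine. Carbonylative coupling should win over direct coupling because copper is absent, the pressure of carbon monoxide is high, and the two ortho substituents on the aryl–palladium species slow direct alkynyl transfer more than they slow insertion. 6-endo closure should win over 5-exo closure because 19 offers the phenol only its β-carbon.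

Step 12
Reactants: 20 5,7-bis(benzyloxy)-2-[4-({(2S,4S)-2-[4-(benzyloxy)phenyl]-4-[(tert-butyldimethylsilyl)oxy]-5,7-dimethoxy-3,4-dihydro-2H-chromen-6-yl}oxy)phenyl]-4H-chromen-4-one
Product: 21 5,7-bis(benzyloxy)-2-[4-({(2S,4S)-2-[4-(benzyloxy)phenyl]-4-hydroxy-5,7-dimethoxy-3,4-dihydro-2H-chromen-6-yl}oxy)phenyl]-4H-chromen-4-one
Conditions: Bu4NF, THF, 0 °C to rt; aq. NH4Cl
Reagents that add atoms: none
Why: Fluoride-mediated desilylation driven by the Si–F bond; the conditions are basic, so the acid-labile carbinol, the flavone and the benzyl ethers are safe, and 21 is best taken on without chromatography on acidic silica.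

Step 13
Reactants: 21 5,7-bis(benzyloxy)-2-[4-({(2S,4S)-2-[4-(benzyloxy)phenyl]-4-hydroxy-5,7-dimethoxy-3,4-dihydro-2H-chromen-6-yl}oxy)phenyl]-4H-chromen-4-one
Product: 22 5,7-bis(benzyloxy)-2-[4-({(2S)-2-[4-(benzyloxy)phenyl]-5,7-dimethoxy-4-oxo-3,4-dihydro-2H-chromen-6-yl}oxy)phenyl]-4H-chromen-4-one
Conditions: Dess–Martin periodinane, pyridine, CH2Cl2, 0 °C to rt
Reagents that add atoms: none
Why: Dess–Martin oxidation of the secondary benzylic alcohol by ligand exchange at iodine and intramolecular deprotonation; the pyridine buffer removes the acetic acid that could ionise the carbinol and is too weak a base to open the new flavanone at C2.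

Step 14
Reactants: 22 5,7-bis(benzyloxy)-2-[4-({(2S)-2-[4-(benzyloxy)phenyl]-5,7-dimethoxy-4-oxo-3,4-dihydro-2H-chromen-6-yl}oxy)phenyl]-4H-chromen-4-one
Product: 23 5,7-dihydroxy-2-[4-({(2S)-5-hydroxy-2-(4-hydroxyphenyl)-7-methoxy-4-oxo-3,4-dihydro-2H-chromen-6-yl}oxy)phenyl]-4H-chromen-4-one (CNP0269971.1)
Conditions: BCl3, C6HMe5, CH2Cl2, −78 to 0 °C; then MeOH, aq. NaHCO3
Reagents that add atoms: none
Why: Lewis acid ether cleavage: BCl3 removes the three benzyl groups, whose cations are trapped by pentamethylbenzene before they can alkylate the phloroglucinol-type rings, and it cleaves the C5 methyl ether through a six-membered chelate with the C4 ketone. The unchelated C7 methyl ether and the diaryl ether should survive at or below 0 °C, and the low temperature should keep C2 intact.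

## Compound list

1 | syringaldehyde (4-hydroxy-3,5-dimethoxybenzaldehyde) | COc1cc(C=O)cc(OC)c1O | starting material
2 | methyl 4-fluorobenzoate | COC(=O)c1ccc(F)cc1 | starting material
3 | methyl 4-(4-formyl-2,6-dimethoxyphenoxy)benzoate | COC(=O)c1ccc(Oc2c(OC)cc(C=O)cc2OC)cc1 | intermediate
4 | methyl 4-[4-(formyloxy)-2,6-dimethoxyphenoxy]benzoate | COC(=O)c1ccc(Oc2c(OC)cc(OC=O)cc2OC)cc1 | intermediate (not isolated)
5 | methyl 4-(4-hydroxy-2,6-dimethoxyphenoxy)benzoate | COC(=O)c1ccc(Oc2c(OC)cc(O)cc2OC)cc1 | intermediate
6 | methyl 4-(3-acetyl-4-hydroxy-2,6-dimethoxyphenoxy)benzoate | COC(=O)c1ccc(Oc2c(OC)cc(O)c(C(C)=O)c2OC)cc1 | intermediate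
7 | methyl 4-{3-[(2E)-3-(dimethylamino)prop-2-enoyl]-4-hydroxy-2,6-dimethoxyphenoxy}benzoate | COC(=O)c1ccc(Oc2c(OC)cc(O)c(C(=O)/C=C/N(C)C)c2OC)cc1 | intermediate (not isolated)
8 | methyl 4-[(5,7-dimethoxy-4-oxo-4H-chromen-6-yl)oxy]benzoate | COC(=O)c1ccc(Oc2c(OC)cc3occc(=O)c3c2OC)cc1 | intermediate
9 | 4-(benzyloxy)phenylboronic acid | OB(O)c1ccc(OCc2ccccc2)cc1 | starting material
10 | methyl 4-({(2S)-2-[4-(benzyloxy)phenyl]-5,7-dimethoxy-4-oxo-3,4-dihydro-2H-chromen-6-yl}oxy)benzoate | O=C1C[C@@H](c2ccc(OCc3ccccc3)cc2)Oc2cc(OC)c(Oc3ccc(cc3)C(=O)OC)c(OC)c12 | intermediate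
11 | methyl 4-({(2S,4S)-2-[4-(benzyloxy)phenyl]-4-hydroxy-5,7-dimethoxy-3,4-dihydro-2H-chromen-6-yl}oxy)benzoate (2,4-cis) | O[C@H]1C[C@@H](c2ccc(OCc3ccccc3)cc2)Oc2cc(OC)c(Oc3ccc(cc3)C(=O)OC)c(OC)c12 | intermediate
12 | methyl 4-({(2S,4S)-2-[4-(benzyloxy)phenyl]-4-[(tert-butyldimethylsilyl)oxy]-5,7-dimethoxy-3,4-dihydro-2H-chromen-6-yl}oxy)benzoate | CC(C)(C)[Si](C)(C)O[C@H]1C[C@@H](c2ccc(OCc3ccccc3)cc2)Oc2cc(OC)c(Oc3ccc(cc3)C(=O)OC)c(OC)c12 | intermediate
13 | [4-({(2S,4S)-2-[4-(benzyloxy)phenyl]-4-[(tert-butyldimethylsilyl)oxy]-5,7-dimethoxy-3,4-dihydro-2H-chromen-6-yl}oxy)phenyl]methanol | CC(C)(C)[Si](C)(C)O[C@H]1C[C@@H](c2ccc(OCc3ccccc3)cc2)Oc2cc(OC)c(Oc3ccc(CO)cc3)c(OC)c12 | intermediate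
14 | 4-({(2S,4S)-2-[4-(benzyloxy)phenyl]-4-[(tert-butyldimethylsilyl)oxy]-5,7-dimethoxy-3,4-dihydro-2H-chromen-6-yl}oxy)benzaldehyde | CC(C)(C)[Si](C)(C)O[C@H]1C[C@@H](c2ccc(OCc3ccccc3)cc2)Oc2cc(OC)c(Oc3ccc(C=O)cc3)c(OC)c12 | intermediate (not isolated)
15 | {[(2S,4S)-2-[4-(benzyloxy)phenyl]-6-(4-ethynylphenoxy)-5,7-dimethoxy-3,4-dihydro-2H-chromen-4-yl]oxy}(tert-butyl)dimethylsilane | CC(C)(C)[Si](C)(C)O[C@H]1C[C@@H](c2ccc(OCc3ccccc3)cc2)Oc2cc(OC)c(Oc3ccc(cc3)C#C)c(OC)c12 | intermediate
16 | 3,5-bis(benzyloxy)phenol | Oc1cc(OCc2ccccc2)cc(OCc2ccccc2)c1 | starting material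
17 | 3,5-bis(benzyloxy)-2-iodophenol | Oc1cc(OCc2ccccc2)cc(OCc2ccccc2)c1I | intermediate
18 | 1-[2,4-bis(benzyloxy)-6-hydroxyphenyl]-3-[4-({(2S,4S)-2-[4-(benzyloxy)phenyl]-4-[(tert-butyldimethylsilyl)oxy]-5,7-dimethoxy-3,4-dihydro-2H-chromen-6-yl}oxy)phenyl]prop-2-yn-1-one | CC(C)(C)[Si](C)(C)O[C@H]1C[C@@H](c2ccc(OCc3ccccc3)cc2)Oc2cc(OC)c(Oc3ccc(cc3)C#CC(=O)c3c(O)cc(OCc4ccccc4)cc3OCc3ccccc3)c(OC)c12 | intermediate (not isolated)
19 | 1-[2,4-bis(benzyloxy)-6-hydroxyphenyl]-3-(diethylamino)-3-[4-({(2S,4S)-2-[4-(benzyloxy)phenyl]-4-[(tert-butyldimethylsilyl)oxy]-5,7-dimethoxy-3,4-dihydro-2H-chromen-6-yl}oxy)phenyl]prop-2-en-1-one (alkene geometry not defined) | CC(C)(C)[Si](C)(C)O[C@H]1C[C@@H](c2ccc(OCc3ccccc3)cc2)Oc2cc(OC)c(Oc3ccc(cc3)C(=CC(=O)c3c(O)cc(OCc4ccccc4)cc3OCc3ccccc3)N(CC)CC)c(OC)c12 | intermediate (not isolated)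
20 | 5,7-bis(benzyloxy)-2-[4-({(2S,4S)-2-[4-(benzyloxy)phenyl]-4-[(tert-butyldimethylsilyl)oxy]-5,7-dimethoxy-3,4-dihydro-2H-chromen-6-yl}oxy)phenyl]-4H-chromen-4-one | CC(C)(C)[Si](C)(C)O[C@H]1C[C@@H](c2ccc(OCc3ccccc3)cc2)Oc2cc(OC)c(Oc3ccc(cc3)-c3cc(=O)c4c(OCc5ccccc5)cc(OCc5ccccc5)cc4o3)c(OC)c12 | intermediate
21 | 5,7-bis(benzyloxy)-2-[4-({(2S,4S)-2-[4-(benzyloxy)phenyl]-4-hydroxy-5,7-dimethoxy-3,4-dihydro-2H-chromen-6-yl}oxy)phenyl]-4H-chromen-4-one | O[C@H]1C[C@@H](c2ccc(OCc3ccccc3)cc2)Oc2cc(OC)c(Oc3ccc(cc3)-c3cc(=O)c4c(OCc5ccccc5)cc(OCc5ccccc5)cc4o3)c(OC)c12 | intermediate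
22 | 5,7-bis(benzyloxy)-2-[4-({(2S)-2-[4-(benzyloxy)phenyl]-5,7-dimethoxy-4-oxo-3,4-dihydro-2H-chromen-6-yl}oxy)phenyl]-4H-chromen-4-one | O=C1C[C@@H](c2ccc(OCc3ccccc3)cc2)Oc2cc(OC)c(Oc3ccc(cc3)-c3cc(=O)c4c(OCc5ccccc5)cc(OCc5ccccc5)cc4o3)c(OC)c12 | intermediate
23 | 5,7-dihydroxy-2-[4-({(2S)-5-hydroxy-2-(4-hydroxyphenyl)-7-methoxy-4-oxo-3,4-dihydro-2H-chromen-6-yl}oxy)phenyl]-4H-chromen-4-one (CNP0269971.1) | COc1cc2c(c(O)c1Oc1ccc(-c3cc(=O)c4c(O)cc(O)cc4o3)cc1)C(=O)C[C@@H](c1ccc(O)cc1)O2 | target

## Step count and least certain steps

Total step count: 14. Longest linear sequence: 13 steps (steps 1 to 9 and 11 to 14, from 1); step 10 is a one-step branch.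

**Step 11 (key step).** Three processes could go wrong. Alkynyl transfer to the aryl–palladium species could occur before carbon monoxide insertion, followed by 5-endo closure of the phenol onto the alkyne. The phenol could close 5-exo on the ynone before the amine has added. The electron-rich, doubly ortho-substituted iodide could add slowly to palladium and lose iodine reductively. Fallback: a condensation–oxidative cyclisation route that needs neither palladium nor carbon monoxide. It sets out from 14, which is isolated for this purpose by ending step 9 after the MnO2 stage. Claisen–Schmidt condensation of 14 with purchased 1-[2,4-bis(benzyloxy)-6-hydroxyphenyl]ethanone (CC(=O)c1c(O)cc(OCc2ccccc2)cc1OCc1ccccc1) under KOH in EtOH/THF at rt should give the 2'-hydroxychalcone F1. Oxidative cyclisation of F1 with catalytic I2 in DMSO at 110 °C (conjugate addition of the phenol, α-iodination, elimination) should then give the flavone, and the route is rejoined at 20.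

**Step 5.** The peri methoxy group at C5 could slow the carbopalladation, the electron-rich boronic acid could protodeboronate, and facial selectivity could be poor or of the sense opposite to that assumed. Fallback: racemic ring formation followed by kinetic resolution, setting out from 6. Claisen–Schmidt condensation of 6 with purchased 4-(benzyloxy)benzaldehyde (O=Cc1ccc(OCc2ccccc2)cc1) under NaOMe in MeOH should give the chalcone F2. Heating F2 with NaOAc in EtOH should close it by oxa-Michael addition to the racemic flavanone F3. Asymmetric transfer hydrogenation of F3 with RuCl[(S,S)-TsDPEN](p-cymene) and HCO2Na in H2O/EtOAc should reduce only the 2S enantiomer, in the cis sense, while the 2R ketone stays behind and is separated. This gives the (2S,4S)-carbinol directly, so the route is rejoined at 11 and step 6 is not needed, at the cost of half the material.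

**Step 1.** The phenoxide of 1 is weakly nucleophilic (para formyl group) and hindered, so substitution could be slow, and at the temperature required the phenoxide could instead be methylated by the methyl ester. Fallback: copper-catalysed Ullmann-type etherification, setting out from 1. Coupling of 1 with purchased methyl 4-iodobenzoate (COC(=O)c1ccc(I)cc1) under CuI, picolinic acid and K3PO4 in DMSO at 90 °C should form the same C–O bond by oxidative addition and reductive elimination at copper, and the route is rejoined at 3.

**Step 10.** Iodination could take place at the carbon para to the hydroxyl, or twice, and the ortho-iodophenol could lose iodine on storage. Fallback: directed ortho-metalation, setting out from 16. Protection with MOMCl and i-Pr2NEt should give the methoxymethyl ether F4. Lithiation with n-BuLi in THF at −20 °C should occur at the carbon between the methoxymethoxy and benzyloxy groups, the stronger pair of directing groups, and quenching with I2 should give the iodide F5. Removal of the acetal with HCl in MeOH rejoins the route at 17.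

**Step 14.** Benzyl cations could alkylate the liberated phloroglucinol-type rings if trapping is incomplete. The Lewis acid could open the flavanone at C2 once the 4'-phenol is free, with loss of configuration. The unchelated benzyl ethers could cleave only at temperatures that begin to touch the C7 methyl ether. Fallback: two separate, milder operations, setting out from 22. Hydrogenolysis with H2 and Pd/C in EtOAc/THF should remove the three benzyl groups and give the 5-O-methyl triphenol F6, the flavone C2=C3 bond and the C4 ketones being slow to reduce. Chelation-controlled demethylation of F6 with MgI2 in THF/toluene at 60 °C should then cleave only the C5 methyl ether, and the route is rejoined at 23.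

## Further compounds

F1 | step 11 | (2E)-1-[2,4-bis(benzyloxy)-6-hydroxyphenyl]-3-[4-({(2S,4S)-2-[4-(benzyloxy)phenyl]-4-[(tert-butyldimethylsilyl)oxy]-5,7-dimethoxy-3,4-dihydro-2H-chromen-6-yl}oxy)phenyl]prop-2-en-1-one | CC(C)(C)[Si](C)(C)O[C@H]1C[C@@H](c2ccc(OCc3ccccc3)cc2)Oc2cc(OC)c(Oc3ccc(cc3)/C=C/C(=O)c3c(O)cc(OCc4ccccc4)cc3OCc3ccccc3)c(OC)c12
F2 | step 5 | methyl 4-(3-{(2E)-3-[4-(benzyloxy)phenyl]prop-2-enoyl}-4-hydroxy-2,6-dimethoxyphenoxy)benzoate | COC(=O)c1ccc(Oc2c(OC)cc(O)c(C(=O)/C=C/c3ccc(OCc4ccccc4)cc3)c2OC)cc1
F3 | step 5 | racemic methyl 4-({2-[4-(benzyloxy)phenyl]-5,7-dimethoxy-4-oxo-3,4-dihydro-2H-chromen-6-yl}oxy)benzoate | O=C1CC(c2ccc(OCc3ccccc3)cc2)Oc2cc(OC)c(Oc3ccc(cc3)C(=O)OC)c(OC)c12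
F0 | step 1 | none | none
F4 | step 10 | 1,3-bis(benzyloxy)-5-(methoxymethoxy)benzene | COCOc1cc(OCc2ccccc2)cc(OCc2ccccc2)c1
F5 | step 10 | 1,5-bis(benzyloxy)-2-iodo-3-(methoxymethoxy)benzene | COCOc1cc(OCc2ccccc2)cc(OCc2ccccc2)c1I
F6 | step 14 | 5,7-dihydroxy-2-[4-({(2S)-2-(4-hydroxyphenyl)-5,7-dimethoxy-4-oxo-3,4-dihydro-2H-chromen-6-yl}oxy)phenyl]-4H-chromen-4-one | O=C1C[C@@H](c2ccc(O)cc2)Oc2cc(OC)c(Oc3ccc(cc3)-c3cc(=O)c4c(O)cc(O)cc4o3)c(OC)c12
A1 | alternative 1 | 5,7-bis(benzyloxy)-2-[4-(3-{(3R)-3-[4-(benzyloxy)phenyl]-1,3-bis[(tert-butyldimethylsilyl)oxy]propyl}-2-hydroxy-6-methoxy-4-[(triisopropylsilyl)oxy]phenoxy)phenyl]-4H-chromen-4-one (C4 carbon added; configuration at C4 not defined) | COc1cc(O[Si](C(C)C)(C(C)C)C(C)C)c(C(O[Si](C)(C)C(C)(C)C)C[C@@H](O[Si](C)(C)C(C)(C)C)c2ccc(OCc3ccccc3)cc2)c(O)c1Oc1ccc(cc1)-c1cc(=O)c2c(OCc3ccccc3)cc(OCc3ccccc3)cc2o1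
A2 | alternative 1 | 5,7-bis(benzyloxy)-2-{4-[(2-methoxy-4-oxocyclobut-2-en-1-yl)oxy]phenyl}-4H-chromen-4-one | COC1=CC(=O)C1Oc1ccc(cc1)-c1cc(=O)c2c(OCc3ccccc3)cc(OCc3ccccc3)cc2o1
A3 | alternative 1 | (5R)-5-[4-(benzyloxy)phenyl]-3,5-bis[(tert-butyldimethylsilyl)oxy]-1-[(triisopropylsilyl)oxy]pent-1-yne (configuration at C3 not defined) | CC(C)[Si](C(C)C)(C(C)C)OC#CC(O[Si](C)(C)C(C)(C)C)C[C@@H](O[Si](C)(C)C(C)(C)C)c1ccc(OCc2ccccc2)cc1
A4 | alternative 2 | 2-{4-[4-(benzyloxy)-2,6-dimethoxyphenoxy]phenyl}-5,7-dihydroxy-4H-chromen-4-one | Oc1cc(O)c2c(c1)oc(cc2=O)-c1ccc(Oc2c(OC)cc(OCc3ccccc3)cc2OC)cc1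
A5 | alternative 2 | methyl 4-(6-{4-[4-(benzyloxy)-2,6-dimethoxyphenoxy]phenyl}-4-oxo-4H-pyran-2-yl)-3-oxobutanoate | COC(=O)CC(=O)Cc1cc(=O)cc(o1)-c1ccc(Oc2c(OC)cc(OCc3ccccc3)cc2OC)cc1
A6 | alternative 3 | 4-[(2S)-6-{4-[5,7-bis(benzyloxy)-4-oxo-4H-chromen-2-yl]phenoxy}-5,7-dimethoxy-4-oxo-3,4-dihydro-2H-chromen-2-yl]phenyl acetate | COc1cc2c(c(OC)c1Oc1ccc(-c3cc(=O)c4c(OCc5ccccc5)cc(OCc5ccccc5)cc4o3)cc1)C(=O)C[C@@H](c1ccc(OC(C)=O)cc1)O2
A7 | alternative 3 | (3S)-3-[4-(acetyloxy)phenyl]-3-(4-{4-[5,7-bis(benzyloxy)-4-oxo-4H-chromen-2-yl]phenoxy}-3,5-dimethoxyphenoxy)propanoic acid | OC(=O)C[C@@H](c1ccc(OC(C)=O)cc1)Oc1cc(OC)c(Oc2ccc(cc2)-c2cc(=O)c3c(OCc4ccccc4)cc(OCc4ccccc4)cc3o2)c(OC)c1
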